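The target is an isoflavan whose ring C (O1, C2, C3, C4, C4a, C8a) holds a one-carbon, one-oxygen unit, C2–O1, between the benzylic carbon C3 and the ring A carbon C8a. The route rests on inserting this unit from ethyl formate into an open-chain 2-bromodeoxybenzoin (ring A–C4(=O)–C3H2–ring B): C-formylation at C3 and copper-catalysed O-arylation of the resulting enolate oxygen at C8a close ring C as an isoflavone in one pot. The key step exploits the acidity of C3 between the C4 carbonyl and ring B and the ortho relation of C8a to C4. A Claisen rearrangement then installs the 1,1-dimethylallyl group, and a final asymmetric transfer hydrogenation sets C3.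

Key step: step 6

Remark: isoflavan numbering is used (ring A = C4a, C5 to C8, C8a; ring C = O1, C2, C3, C4, C4a, C8a; ring B = C1′ to C6′); the stereocentre of the target is (3S), and compounds 1, 2, 4, 6, 8, 10 and 14 are taken as commercial.

Step 1
Reactants: 1 2,3,4-trihydroxybenzaldehyde; 2 prenyl bromide
Product: 3 2,3-dihydroxy-4-(3-methylbut-2-enyloxy)benzaldehyde
Conditions: Li2CO3, DMF, 45 °C
Reagents that add atoms: prenyl bromide (1-bromo-3-methylbut-2-ene), CC(C)=CCBr
Why: Williamson ether synthesis in which the weak base ionises only the 4-OH (para to the formyl group, most acidic and not hydrogen-bonded), so O-prenylation should occur there and leave the chelated 2-OH and the 3-OH free.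

Step 2
Reactants: 3 2,3-dihydroxy-4-(3-methylbut-2-enyloxy)benzaldehyde; 4 chloromethyl methyl ether
Product: 5 2-hydroxy-3-(methoxymethoxy)-4-(3-methylbut-2-enyloxy)benzaldehyde
Conditions: NaH (2.2 equiv), DMF, 0 °C; MOMCl (1.0 equiv)
Reagents that add atoms: chloromethyl methyl ether, COCCl
Why: Williamson-type O-alkylation of the dianion, in which the 3-oxide is not stabilised by conjugation or chelation with the formyl group and is the more nucleophilic site, so one equivalent of MOMCl should cap O3 and leave the chelated 2-oxide.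

Step 3
Reactants: 5 2-hydroxy-3-(methoxymethoxy)-4-(3-methylbut-2-enyloxy)benzaldehyde; 6 iodomethane
Product: 7 2-methoxy-3-(methoxymethoxy)-4-(3-methylbut-2-enyloxy)benzaldehyde
Conditions: MeI, K2CO3, DMF, 40 °C
Reagents that add atoms: iodomethane, CI
Why: Williamson methylation of the remaining chelated phenol should fix the 2′-methoxy group of ring B.

Step 4
Reactants: 8 2-bromo-4-hydroxybenzaldehyde; 4 chloromethyl methyl ether
Product: 9 2-bromo-4-(methoxymethoxy)benzaldehyde
Conditions: MOMCl, i-Pr2NEt, CH2Cl2, 0 → 25 °C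
Reagents that add atoms: chloromethyl methyl ether, COCCl
Why: O-alkylation to the MOM acetal masks the future 7-OH, so that the ring A aldehyde stays electrophilic and no phenoxide interferes in steps 5 and 6.

Step 5
Reactants: 7 2-methoxy-3-(methoxymethoxy)-4-(3-methylbut-2-enyloxy)benzaldehyde; 10 p-toluenesulfonohydrazide; 9 2-bromo-4-(methoxymethoxy)benzaldehyde
Product: 13 1-[2-bromo-4-(methoxymethoxy)phenyl]-2-[2-methoxy-3-(methoxymethoxy)-4-(3-methylbut-2-enyloxy)phenyl]ethan-1-one, via tosylhydrazone 11 (not isolated), via aryldiazomethane 12 (not isolated)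
Conditions: TsNHNH2 (1.0 equiv), 1,4-dioxane, 60 °C; then 9 (1.5 equiv), K2CO3, 110 °C
Reagents that add atoms: none
Why: Condensation to the tosylhydrazone, Bamford–Stevens generation of the aryldiazomethane and its addition to aldehyde 9 followed by a 1,2-hydride shift with loss of N2 (aldehyde homologation) should give the deoxybenzoin with the carbonyl on the ring A side.

Step 6
Reactants: 13 1-[2-bromo-4-(methoxymethoxy)phenyl]-2-[2-methoxy-3-(methoxymethoxy)-4-(3-methylbut-2-enyloxy)phenyl]ethan-1-one; 14 ethyl formate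
Product: 16 7-(methoxymethoxy)-3-[2-methoxy-3-(methoxymethoxy)-4-(3-methylbut-2-enyloxy)phenyl]-4H-chromen-4-one, via potassium enolate 15 (not isolated)
Conditions: HCO2Et (10 equiv), t-BuOK (2.2 equiv), THF, 0 → 25 °C; then CuI (10 mol %), 1,10-phenanthroline (20 mol %), DMF, 90 °C, one pot
Reagents that add atoms: ethyl formate, CCOC=O
Why: t-BuOK deprotonates C3, which is acidified by the C4 carbonyl and by ring B, and a crossed Claisen condensation with ethyl formate forms C2–C3, the product being drained from the retro-Claisen equilibrium as the chelated Z β-oxido enone 15. Monovalent copper then adds oxidatively to the C8a–Br bond and reductive elimination with the enolate oxygen forms O1–C8a (Ullmann-type intramolecular O-arylation). The closest known reaction types are the formate synthesis of isoflavones from 2-hydroxydeoxybenzoins, in which the phenol oxygen is already on ring A, and the copper-catalysed cyclisation of 1-(2-bromoaryl)-1,3-dicarbonyl enolates to chromones. Ring C closes as a six-membered ring by attack of the enolate oxygen on the trigonal carbon C8a with the C–Br bond outside the new ring (6-exo-trig), the Z enolate holding O1 beside C8a. No stereocentre arises because C3 is trigonal in the isoflavone; it is set in step 9. The step needs C- over O-formylation, secured by the thermodynamic stability of the β-dicarbonyl enolate, and O-arylation over C-arylation and over intermolecular etherification by ethoxide or tert-butoxide, secured because C-arylation would demand a four-membered ring and the six-membered closure is intramolecular.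

Step 7
Reactants: 16 7-(methoxymethoxy)-3-[2-methoxy-3-(methoxymethoxy)-4-(3-methylbut-2-enyloxy)phenyl]-4H-chromen-4-one
Product: 17 3-[4-hydroxy-2-methoxy-3-(methoxymethoxy)-5-(2-methylbut-3-en-2-yl)phenyl]-7-(methoxymethoxy)-4H-chromen-4-one
Conditions: PhNEt2, 190 °C, sealed tube, argon
Reagents that add atoms: none
Why: Aromatic Claisen rearrangement, in which the [3,3] shift of the aryl prenyl ether delivers the allyl unit with allylic transposition to C5′, the only ortho position of O4′ that carries hydrogen (C3′ is blocked and the para position C1′ is substituted), and tautomerisation restores the phenol.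

Step 8
Reactants: 17 3-[4-hydroxy-2-methoxy-3-(methoxymethoxy)-5-(2-methylbut-3-en-2-yl)phenyl]-7-(methoxymethoxy)-4H-chromen-4-one
Product: 18 3-[3,4-dihydroxy-2-methoxy-5-(2-methylbut-3-en-2-yl)phenyl]-7-hydroxy-4H-chromen-4-one
Conditions: 3 M HCl, MeOH, 45 °C
Reagents that add atoms: none
Why: Acid-catalysed cleavage of both MOM acetals with methanol as trap for the methoxymethyl cation should leave the isoflavone core and the monosubstituted alkene untouched under these mild conditions.

Step 9
Reactants: 18 3-[3,4-dihydroxy-2-methoxy-5-(2-methylbut-3-en-2-yl)phenyl]-7-hydroxy-4H-chromen-4-one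
Product: 22 (3S)-3-[3,4-dihydroxy-2-methoxy-5-(2-methylbut-3-en-2-yl)phenyl]chroman-7-ol, via isoflavanone 19 (not isolated), via cis-isoflavan-4-ol 20 (not isolated), via quinone methide 21 (not isolated)
Conditions: RuCl[(S,S)-TsDPEN](p-cymene) (5 mol %), HCO2H/Et3N (5:2), DMF, 45 °C
Reagents that add atoms: none
Why: Asymmetric transfer hydrogenation cascade of the type known for isoflavones and isoflavanones, in which the divalent ruthenium hydride reduces C2=C3 by conjugate addition, the isoflavanone racemises at C3 through its enol while the (S,S)-catalyst reduces the (3S)-ketone faster to the cis-(3S,4S)-alcohol (dynamic kinetic resolution, which sets C3), and the 7-OH para to C4 expels water to a quinone methide that takes up hydride at C4, so that C3 should keep its configuration.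

Compound list
1 | 2,3,4-trihydroxybenzaldehyde | O=Cc1ccc(O)c(O)c1O | starting material
2 | prenyl bromide (1-bromo-3-methylbut-2-ene) | CC(C)=CCBr | starting material
3 | 2,3-dihydroxy-4-(3-methylbut-2-enyloxy)benzaldehyde | O=Cc1ccc(OCC=C(C)C)c(O)c1O | intermediate
4 | chloromethyl methyl ether | COCCl | starting material
5 | 2-hydroxy-3-(methoxymethoxy)-4-(3-methylbut-2-enyloxy)benzaldehyde | O=Cc1ccc(OCC=C(C)C)c(OCOC)c1O | intermediate
6 | iodomethane | CI | starting material
7 | 2-methoxy-3-(methoxymethoxy)-4-(3-methylbut-2-enyloxy)benzaldehyde | O=Cc1ccc(OCC=C(C)C)c(OCOC)c1OC | intermediate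
8 | 2-bromo-4-hydroxybenzaldehyde | O=Cc1ccc(O)cc1Br | starting material
9 | 2-bromo-4-(methoxymethoxy)benzaldehyde | O=Cc1ccc(OCOC)cc1Br | intermediate
10 | p-toluenesulfonohydrazide | Cc1ccc(cc1)S(=O)(=O)NN | starting material
11 | (E)-tosylhydrazone of aldehyde 7 | Cc1ccc(cc1)S(=O)(=O)N/N=C/c1ccc(OCC=C(C)C)c(OCOC)c1OC | intermediate
12 | 1-(diazomethyl)-2-methoxy-3-(methoxymethoxy)-4-(3-methylbut-2-enyloxy)benzene | [N-]=[N+]=Cc1ccc(OCC=C(C)C)c(OCOC)c1OC | intermediate
13 | 1-[2-bromo-4-(methoxymethoxy)phenyl]-2-[2-methoxy-3-(methoxymethoxy)-4-(3-methylbut-2-enyloxy)phenyl]ethan-1-one | O=C(Cc1ccc(OCC=C(C)C)c(OCOC)c1OC)c1ccc(OCOC)cc1Br | intermediate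
14 | ethyl formate | CCOC=O | starting material
15 | potassium (Z)-3-[2-bromo-4-(methoxymethoxy)phenyl]-2-[2-methoxy-3-(methoxymethoxy)-4-(3-methylbut-2-enyloxy)phenyl]-3-oxoprop-1-en-1-olate | [K+].[O-]/C=C(\C(=O)c1ccc(OCOC)cc1Br)c1ccc(OCC=C(C)C)c(OCOC)c1OC | intermediate
16 | 7-(methoxymethoxy)-3-[2-methoxy-3-(methoxymethoxy)-4-(3-methylbut-2-enyloxy)phenyl]-4H-chromen-4-one | O=c1c(-c2ccc(OCC=C(C)C)c(OCOC)c2OC)coc2cc(OCOC)ccc12 | intermediate
17 | 3-[4-hydroxy-2-methoxy-3-(methoxymethoxy)-5-(2-methylbut-3-en-2-yl)phenyl]-7-(methoxymethoxy)-4H-chromen-4-one | O=c1c(-c2cc(C(C)(C)C=C)c(O)c(OCOC)c2OC)coc2cc(OCOC)ccc12 | intermediate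
18 | 3-[3,4-dihydroxy-2-methoxy-5-(2-methylbut-3-en-2-yl)phenyl]-7-hydroxy-4H-chromen-4-one | O=c1c(-c2cc(C(C)(C)C=C)c(O)c(O)c2OC)coc2cc(O)ccc12 | intermediate
19 | racemic 3-[3,4-dihydroxy-2-methoxy-5-(2-methylbut-3-en-2-yl)phenyl]-7-hydroxychroman-4-one | O=C1c2ccc(O)cc2OCC1c1cc(C(C)(C)C=C)c(O)c(O)c1OC | intermediate
20 | (3S,4S)-3-[3,4-dihydroxy-2-methoxy-5-(2-methylbut-3-en-2-yl)phenyl]chromane-4,7-diol (cis) | C=CC(C)(C)c1cc([C@H]2COc3cc(O)ccc3[C@H]2O)c(OC)c(O)c1O | intermediate
21 | (3S)-3-[3,4-dihydroxy-2-methoxy-5-(2-methylbut-3-en-2-yl)phenyl]-2,3-dihydro-7H-chromen-7-one (para-quinone methide) | C=CC(C)(C)c1cc([C@H]2COC3=CC(=O)C=CC3=C2)c(OC)c(O)c1O | intermediate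
22 | (3S)-3-[3,4-dihydroxy-2-methoxy-5-(2-methylbut-3-en-2-yl)phenyl]chroman-7-ol | C=CC(C)(C)c1cc([C@H]2COc3cc(O)ccc3C2)c(OC)c(O)c1O | target

Total step count: 9. Longest linear sequence: 8 steps (steps 1, 2, 3, 5, 6, 7, 8, 9).

Steps most likely to fail

Step 5. The aryldiazomethane may be lost to azine formation or carbene dimerisation before it adds to the only moderately electrophilic 4-alkoxybenzaldehyde, and in the adduct aryl migration or epoxide closure may compete with the hydride shift. The fallback turns ring A into an acyl anion equivalent and sets out from 9. Abramov-type addition of diethyl trimethylsilyl phosphite to 9 should give diethyl {[2-bromo-4-(methoxymethoxy)phenyl](trimethylsilyloxy)methyl}phosphonate F1. Deprotonation with LDA in THF at −78 °C and Horner–Wadsworth–Emmons reaction with aldehyde 7 should give the silyl enol ether 1-[2-bromo-4-(methoxymethoxy)phenyl]-2-[2-methoxy-3-(methoxymethoxy)-4-(3-methylbut-2-enyloxy)phenyl]-1-(trimethylsilyloxy)ethene F2 as an E/Z mixture. Desilylation with TBAF/AcOH then returns to the route at 13.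

Step 7. At 190 °C the prenyl group may be lost, the product may isomerise further by the abnormal (ene-type) Claisen pathway, and the new phenol may cyclise onto the alkene. The fallback builds the aryl–C(CH3)2 bond by cross-coupling and sets out from 16. Oxidative removal of the prenyl ether with DDQ in CH2Cl2/H2O should give 3-[4-hydroxy-2-methoxy-3-(methoxymethoxy)phenyl]-7-(methoxymethoxy)-4H-chromen-4-one F3. Bromination with NBS in MeCN at 0 °C, ortho to the free phenol (the para position is blocked), should give 3-[5-bromo-4-hydroxy-2-methoxy-3-(methoxymethoxy)phenyl]-7-(methoxymethoxy)-4H-chromen-4-one F4. A Suzuki–Miyaura coupling with 3-methylbut-2-enylboronic acid pinacol ester (Pd(OAc)2, a dialkylbiarylphosphine chosen for branched, γ-selective coupling, K3PO4, THF/H2O) then returns to the route at 17.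

Step 9. Conjugate reduction of the electron-rich 7-hydroxychromone may be slow, the cascade may stall at the alcohol, the catechol may inhibit the catalyst, and the ee may erode if the quinone methide tautomerises to the isoflav-3-ene. The fallback keeps the phenols protected, separates the three reductions and sets out from 17. Conjugate reduction with L-Selectride (THF, −78 °C) should give racemic 3-[4-hydroxy-2-methoxy-3-(methoxymethoxy)-5-(2-methylbut-3-en-2-yl)phenyl]-7-(methoxymethoxy)chroman-4-one F5. Asymmetric transfer hydrogenation with dynamic kinetic resolution (RuCl[(S,S)-TsDPEN](p-cymene), HCO2H/Et3N) should give (3S,4S)-3-[4-hydroxy-2-methoxy-3-(methoxymethoxy)-5-(2-methylbut-3-en-2-yl)phenyl]-7-(methoxymethoxy)chroman-4-ol F6. Ionic hydrogenation with Et3SiH/TFA in CH2Cl2 at −20 → 0 °C should remove the benzylic hydroxyl and both MOM groups and return to the route at 22.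

Further compounds
F1 | step 5 | diethyl {[2-bromo-4-(methoxymethoxy)phenyl](trimethylsilyloxy)methyl}phosphonate (racemic) | CCOP(=O)(OCC)C(O[Si](C)(C)C)c1ccc(OCOC)cc1Br
F2 | step 5 | 1-[2-bromo-4-(methoxymethoxy)phenyl]-2-[2-methoxy-3-(methoxymethoxy)-4-(3-methylbut-2-enyloxy)phenyl]-1-(trimethylsilyloxy)ethene (E/Z mixture) | C[Si](C)(C)OC(=Cc1ccc(OCC=C(C)C)c(OCOC)c1OC)c1ccc(OCOC)cc1Br
F3 | step 7 | 3-[4-hydroxy-2-methoxy-3-(methoxymethoxy)phenyl]-7-(methoxymethoxy)-4H-chromen-4-one | O=c1c(-c2ccc(O)c(OCOC)c2OC)coc2cc(OCOC)ccc12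
F4 | step 7 | 3-[5-bromo-4-hydroxy-2-methoxy-3-(methoxymethoxy)phenyl]-7-(methoxymethoxy)-4H-chromen-4-one | O=c1c(-c2cc(Br)c(O)c(OCOC)c2OC)coc2cc(OCOC)ccc12
F5 | step 9 | racemic 3-[4-hydroxy-2-methoxy-3-(methoxymethoxy)-5-(2-methylbut-3-en-2-yl)phenyl]-7-(methoxymethoxy)chroman-4-one | O=C1c2ccc(OCOC)cc2OCC1c1cc(C(C)(C)C=C)c(O)c(OCOC)c1OC
F6 | step 9 | (3S,4S)-3-[4-hydroxy-2-methoxy-3-(methoxymethoxy)-5-(2-methylbut-3-en-2-yl)phenyl]-7-(methoxymethoxy)chroman-4-ol | C=CC(C)(C)c1cc([C@H]2COc3cc(OCOC)ccc3[C@H]2O)c(OC)c(OCOC)c1O
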